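**Retrosynthetic overview**
1. Target 28 ⇐ ketone 27 (catalyst-controlled epoxidation of the ring alkene, oxirane syn to the C11' side chain) ⇐ sipholenol A 26 (oxidation at C3) ⇐ keto diol 25 (equatorial methyl addition at C10).
2. Key disconnection 25 ⇒ 22: one Lewis-acid cascade on an acyclic bis-oxirane silyl enol ether attached to the finished hydroazulene first makes the C6–C11 bond (cyclohexanone ring) and then the O–C2 bond (oxepane ring). Enabling feature: the ring oxygen sits on C7, vicinal to the quaternary C6 and 1,5 to the gem-dimethyl carbon C2, and C11 is α to the C10 carbonyl; a trans-6,7-oxirane is therefore the electrophile for the enol ether carbon C11 and, once opened, the alkoxide that closes the seven-membered ether ring on the tertiary carbon of the 2,3-oxirane.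
3. 22 ⇐ enone 21 ⇐ aldol union at C11–C12 of bis-oxirane 18 (double Shi epoxidation of (E)-geranylacetone, which supplies C2–C11) with hydroazulene aldehyde 16.
4. 16 ⇐ Johnson–Claisen transposition (sets C11', brings in C12' and C12) ⇐ cis-fused hydroxy enone 12 ⇐ SmI2 ketyl–enone closure of the cyclopentane on cycloheptadienone 11 ⇐ one-carbon ring expansion of a cyclohexadienone that receives C3' by copper-catalysed asymmetric conjugate addition.
5. Order of ring formation: six-membered carbocycle (step 1, enlarged to the seven-membered carbocycle in step 5) → cyclopentane (step 7) → cyclohexane → oxepane (both in step 16; the oxepane closes last and completes the ring skeleton); the oxirane is added to the finished skeleton in step 19.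

Key step: step 16

Remark: locants follow the two farnesyl-type halves: left half C2 (CMe2 on the ring oxygen), C3, C4, C5, C6 (quaternary C–Me), C7 (CH–O), C8, C9, C10 (C(Me)OH), C11 (CH), C12; right half C12' (CH2), C11' (ring CH), C10' (C–Me of the alkene), C9', C8', C7' and C3' (ring-fusion CH), C6' (C(Me)OH), C5', C4', C2' (CMe2). (E)-Geranylacetone and both enantiomers of the fructose-derived epoxidation ketone are assumed purchasable, and the oxirane is treated as a functional group of the finished skeleton.

**Route**

Step 1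
Reactants: 1 isobutyraldehyde; 2 pent-1-en-3-one
Product: 3 2,4,4-trimethylcyclohex-2-en-1-one
Conditions: H2SO4 (cat.), PhMe, 45 °C then reflux (Dean–Stark)
Reagents that add atoms: none
Why: Acid-catalysed Robinson annulation (Michael addition of the aldehyde enol to the vinyl ketone, then aldol condensation of the ethyl ketone onto the now non-enolisable aldehyde) should give the 4,4-dimethylcyclohexenone that already carries the future C10' methyl group; no stereocentre is formed.

Step 2
Reactants: 3 2,4,4-trimethylcyclohex-2-en-1-one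
Product: 4 2,4,4-trimethylcyclohexa-2,5-dien-1-one
Conditions: DDQ, 1,4-dioxane, reflux
Reagents that add atoms: none
Why: DDQ dehydrogenation of a 4,4-disubstituted cyclohexenone can only introduce the C5=C6 double bond and should give the cross-conjugated dienone, whose two ring faces are enantiotopic.

Step 3
Reactants: 4 2,4,4-trimethylcyclohexa-2,5-dien-1-one; 5 2-(2-bromoethyl)-2-methyl-1,3-dioxolane
Product: 7 (6R)-trimethylsilyl dienol ether of the conjugate adduct, via Grignard reagent 6 (not isolated)
Conditions: Mg, 2-MeTHF, 25 °C (gives 6); then 4, CuBr·SMe2 (5 mol %), (R)-1-[(S)-2-(diphenylphosphino)ferrocenyl]ethyldicyclohexylphosphine or its antipode as required for the 6R product (6 mol %), TMSCl, t-BuOMe, −78 °C; Et3N, pentane filtration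
Reagents that add atoms: chlorotrimethylsilane C[Si](C)(C)Cl
Why: Copper-catalysed asymmetric conjugate addition of a Grignard reagent: the alkyl group should add to C5 of the unsubstituted enone arm (the 2-methyl arm is deactivated), the chiral ferrocenyl diphosphine on monovalent copper selecting one enantiotopic ring face and thereby setting C3' (R), and TMSCl traps the magnesium enolate as the regiodefined cross-conjugated silyl dienol ether.

Step 4
Reactants: 7 (6R)-trimethylsilyl dienol ether
Product: 8 siloxy vinylcyclopropane (5R; both cyclopropane faces)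
Conditions: Et2Zn, CH2I2, CH2Cl2, 0 °C
Reagents that add atoms: diiodomethane ICI
Why: Simmons–Smith cyclopropanation (Furukawa variant) should occur at the electron-rich silyl enol ether double bond rather than at the hindered trisubstituted alkene; the two new cyclopropane stereocentres are unselective and irrelevant because both are destroyed in step 5.

Step 5
Reactants: 8 siloxy vinylcyclopropane
Product: 10 (5R)-2,4,4-trimethyl-5-[2-(2-methyl-1,3-dioxolan-2-yl)ethyl]cyclohepta-2,6-dien-1-one, via chloro ketone 9 (not isolated)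
Conditions: FeCl3 (2.2 equiv), DMF, 0 → 23 °C; then NaOAc, MeOH, 40 °C
Reagents that add atoms: none
Why: Oxidative ring expansion of a siloxycyclopropane with FeCl3 (one-electron oxidation, opening of the internal cyclopropane bond to the ring-enlarged β-keto radical, chlorine transfer to give 9) followed by E1cB loss of HCl should insert C8' and deliver the cross-conjugated cycloheptadienone; C3' is untouched.

Step 6
Reactants: 10 cycloheptadienone ketal
Product: 11 (5R)-2,4,4-trimethyl-5-(3-oxobutyl)cyclohepta-2,6-dien-1-one
Conditions: 1 M HCl, THF, 0 → 23 °C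
Reagents that add atoms: water O
Why: Acid-catalysed ketal hydrolysis should release the methyl ketone needed for the cyclopentane closure without affecting the dienone.

Step 7
Reactants: 11 diketone
Product: 12 (1R,3aR,8aR)-1-hydroxy-1,4,4,6-tetramethyl-2,3,3a,4,8,8a-hexahydroazulen-7(1H)-one
Conditions: SmI2 (2.2 equiv), HMPA, THF, −78 °C (0.01 M); sat. aq. NH4Cl
Reagents that add atoms: none
Why: SmI2-mediated ketyl–olefin (ketone–enone) reductive cyclisation, 5-exo-trig at C7' of the disubstituted enone arm, should close the cyclopentane: the ring fusion is cis because the tether on C3' can reach the adjacent carbon only from its own face (C7' R), the samarium-bound oxygen turns away from C8' so that the hydroxyl ends up syn to H7' (C6' R), and protonation of the samarium enolate at C8' on work-up leaves the 2-methyl enone arm as the conjugated ketone.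

Step 8
Reactants: 12 hydroxy enone
Product: 13 triethylsilyl ether of 12
Conditions: TESOTf, 2,6-lutidine, CH2Cl2, −78 → 0 °C
Reagents that add atoms: triethylsilyl trifluoromethanesulfonate CC[Si](CC)(CC)OS(=O)(=O)C(F)(F)F
Why: Silylation of a tertiary alcohol with a silyl triflate and a hindered pyridine base should protect the C6' hydroxyl against the bases and Lewis acids used up to step 16.

Step 9
Reactants: 13 silyl-protected enone
Product: 14 (1R,3aR,7S,8aR)-allylic alcohol
Conditions: (R)-2-methyl-CBS-oxazaborolidine (0.5 equiv), catecholborane, PhMe, −78 °C; MeOH, then aq. NaOH wash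
Reagents that add atoms: none
Why: Corey–Bakshi–Shibata reduction (1,2-reduction of the enone by catecholborane) should deliver hydride to the convex face, the oxazaborolidine treating the methyl-bearing alkene carbon as the large group and the C6' methyl under the concave face acting in the same sense, so that the C9' hydroxyl (S) lies on the face opposite to H7'.

Step 10
Reactants: 14 allylic alcohol
Product: 15 ethyl (5S)-hydroazulenylacetate
Conditions: MeC(OEt)3, EtCO2H (cat.), xylene, 140 °C (EtOH distilled off)
Reagents that add atoms: triethyl orthoacetate CC(OCC)(OCC)OCC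
Why: Johnson–Claisen rearrangement: the ketene acetal formed at the C9' oxygen should rearrange suprafacially through the [3,3] transition state, forming the C11'–C12' bond next to the quaternary C2' on the face that the oxygen leaves (C11' S, side chain anti to H7') and moving the double bond to C9'=C10'.

Step 11
Reactants: 15 ethyl ester
Product: 16 hydroazulenylacetaldehyde
Conditions: i-Bu2AlH (1.1 equiv), CH2Cl2, −78 °C; aq. KNaC4H4O6
Reagents that add atoms: none
Why: Reduction of the ester with i-Bu2AlH at low temperature should stop at the aldehyde because the tetrahedral aluminium hemiacetal survives until work-up.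

Step 12
Reactants: 17 (E)-geranylacetone
Product: 18 4-[(2R,3R)-3-{2-[(2R)-3,3-dimethyloxiran-2-yl]ethyl}-3-methyloxiran-2-yl]butan-2-one
Conditions: D-fructose-derived Shi ketone (0.3 equiv), KHSO5 (as Oxone, 2KHSO5·KHSO4·K2SO4), K2CO3, Bu4NHSO4, MeCN/dimethoxymethane/aq. Na2B4O7 buffer, 0 °C
Reagents that add atoms: potassium peroxymonosulfate [K+].[O-]S(=O)(=O)OO
Why: Shi epoxidation: the dioxirane generated from the D-fructose-derived ketone should epoxidise both trisubstituted alkenes through the spiro transition state, giving the (R,R)-6,7-oxirane and the (R)-2,3-oxirane and thus fixing C6, C7 and the temporary C3 centre in the absolute sense.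

Step 13
Reactants: 18 bis-oxirane methyl ketone; 16 hydroazulenylacetaldehyde
Product: 19 β-hydroxy ketone (both C12 epimers)
Conditions: LiN(i-Pr)2 (1.05 equiv), THF, −78 °C, then 16; sat. aq. NH4Cl
Reagents that add atoms: none
Why: Directed aldol addition: kinetic deprotonation at the methyl group of the methyl ketone and addition of the lithium enolate to the aldehyde should join the two halves at the C11–C12 bond; the new carbinol centre is not controlled and is removed in step 14.

Step 14
Reactants: 19 β-hydroxy ketone
Product: 21 E-enone, via mesylate 20 (not isolated)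
Conditions: MsCl, Et3N (5 equiv), CH2Cl2, 0 → 23 °C
Reagents that add atoms: none
Why: Mesylation followed by E1cB elimination of the β-mesyloxy ketone should give the E-enone.

Step 15
Reactants: 21 E-enone
Product: 22 Z triethylsilyl enol ether
Conditions: Et3SiH, RhCl(PPh3)3 (2 mol %), PhMe, 50 °C
Reagents that add atoms: triethylsilane CC[SiH](CC)CC
Why: Rhodium-catalysed 1,4-hydrosilylation of the enone in its s-cis conformation should give regiospecifically the Z triethylsilyl enol ether between C10 and C11, the oxiranes and the ring alkene being inert to the rhodium hydride.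

Step 16
Reactants: 22 Z triethylsilyl enol ether
Product: 25 keto diol (3R,5aR,6R,9aR), via alkoxide 23 (not isolated), via silyl ether 24 (not isolated)
Conditions: MeAlCl2 (1.2 equiv), CH2Cl2, −94 °C, 20 min; MeAlCl2 (1.5 equiv), −78 → −20 °C; then 1 M HCl, THF, 23 °C
Reagents that add atoms: none
Why: Mechanism: the first portion of MeAlCl2 activates the electron-rich 6,7-oxirane and the Z silyl enol ether attacks the tertiary C6 with inversion through a chair transition state (C6–C11 bond, silicon lost from the oxocarbenium ion), giving the cyclohexanone with the C7 oxygen on aluminium (23); on warming with the second portion this oxygen opens the activated terminal oxirane at its tertiary carbon C2 and closes the oxepane (24), and the acidic work-up removes the silyl groups. The closest known reaction types are the MeAlCl2-promoted epoxide-initiated cation–olefin cyclisation terminated by a silyl enol ether and the Lewis-acid oxa-/carbacyclisation cascades of 1,5-diepoxides that give trans-fused oxepane–cyclohexane units. Modes of closure: the cyclohexanone ring closes 6-endo with respect to both partners (the enol ether double bond and both oxirane carbons lie in the new ring, the broken C6–O bond is exocyclic), and the oxepane ring closes 7-endo-tet at C2 with the former oxirane oxygen becoming the exocyclic C3 hydroxyl. Stereocontrol: C6 (R) arises by inversion of the (6R,7R)-oxirane, C7 (R) and C3 (R) are carried over from the oxiranes, and C11 (R) follows from the chair with the Z enol ether placing the side chain equatorial, which is also the thermodynamic epimer next to the ketone, so the ring fusion is trans. Selectivity needed: carbon must react before oxygen, which rests on the far higher nucleophilicity of the enol ether and on dosing the Lewis acid at −94 °C so that the terminal oxirane is engaged only once the C7 alkoxide exists, and the oxygen must open the terminal oxirane 7-endo rather than 6-exo, which rests on the cation-stabilising gem-dimethyl carbon C2 under strong Lewis-acid activation. The ring alkene and the tertiary silyl ether of the hydroazulene are bystanders because the enol ether terminator leaves no free carbocation.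

Step 17
Reactants: 25 keto diol
Product: 26 sipholenol A
Conditions: MeLi (6 equiv), CeCl3 (6 equiv), THF, −78 °C; sat. aq. NH4Cl
Reagents that add atoms: methyllithium [Li]C
Why: 1,2-Addition of the organocerium reagent (chosen to suppress enolisation at C11) should occur from the equatorial direction because the axial approach to C10 is blocked by the syn-axial C6 methyl group, giving the equatorial methyl and the axial hydroxyl (C10 S); the two free hydroxyl groups only consume base.

Step 18
Reactants: 26 sipholenol A
Product: 27 ketone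
Conditions: Dess–Martin periodinane, CH2Cl2, 23 °C
Reagents that add atoms: none
Why: Dess–Martin oxidation can only affect the single secondary alcohol at C3 (the other two hydroxyl groups are tertiary) and should give the oxepan-3-one.

Step 19
Reactants: 27 ketone
Product: 28 CNP0259752.1 (target)
Conditions: L-fructose-derived (enantiomeric) Shi ketone (0.5 equiv), KHSO5 (as Oxone, 2KHSO5·KHSO4·K2SO4), K2CO3, Bu4NHSO4, MeCN/dimethoxymethane/aq. buffer (pH 10.5), 0 °C
Reagents that add atoms: potassium peroxymonosulfate [K+].[O-]S(=O)(=O)OO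
Why: Shi epoxidation under catalyst control: with C8' and the C10' methyl group as the trans pair of the trisubstituted ring alkene, the dioxirane of the L-fructose-derived ketone should transfer oxygen to the face syn to the C11' side chain (C9' S, C10' R), and the hindered ketone and the tertiary alcohols are not expected to react.

**Compound list**
1 | isobutyraldehyde (2-methylpropanal) | CC(C)C=O | starting material
2 | pent-1-en-3-one (ethyl vinyl ketone) | CCC(=O)C=C | starting material
3 | 2,4,4-trimethylcyclohex-2-en-1-one | CC1=CC(C)(C)CCC1=O | intermediate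
4 | 2,4,4-trimethylcyclohexa-2,5-dien-1-one | CC1=CC(C)(C)C=CC1=O | intermediate
5 | 2-(2-bromoethyl)-2-methyl-1,3-dioxolane | CC1(CCBr)OCCO1 | starting material
6 | [2-(2-methyl-1,3-dioxolan-2-yl)ethyl]magnesium bromide (not isolated) | CC1(CC[Mg]Br)OCCO1 | intermediate
7 | trimethyl({(6R)-3,5,5-trimethyl-6-[2-(2-methyl-1,3-dioxolan-2-yl)ethyl]cyclohexa-1,3-dien-2-yl}oxy)silane | CC1=CC(C)(C)[C@H](CCC2(C)OCCO2)C=C1O[Si](C)(C)C | intermediate
8 | trimethyl({(5R)-2,4,4-trimethyl-5-[2-(2-methyl-1,3-dioxolan-2-yl)ethyl]bicyclo[4.1.0]hept-2-en-1-yl}oxy)silane (both cyclopropane faces) | CC1=CC(C)(C)[C@H](CCC2(C)OCCO2)C2CC12O[Si](C)(C)C | intermediate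
9 | (5S)-6-chloro-2,4,4-trimethyl-5-[2-(2-methyl-1,3-dioxolan-2-yl)ethyl]cyclohept-2-en-1-one (not isolated; both C6 epimers) | CC1=CC(C)(C)[C@H](CCC2(C)OCCO2)C(Cl)CC1=O | intermediate
10 | (5R)-2,4,4-trimethyl-5-[2-(2-methyl-1,3-dioxolan-2-yl)ethyl]cyclohepta-2,6-dien-1-one | CC1=CC(C)(C)[C@H](CCC2(C)OCCO2)C=CC1=O | intermediate
11 | (5R)-2,4,4-trimethyl-5-(3-oxobutyl)cyclohepta-2,6-dien-1-one | CC1=CC(C)(C)[C@H](CCC(C)=O)C=CC1=O | intermediate
12 | (1R,3aR,8aR)-1-hydroxy-1,4,4,6-tetramethyl-2,3,3a,4,8,8a-hexahydroazulen-7(1H)-one | CC1=CC(C)(C)[C@@H]2CC[C@@](C)(O)[C@@H]2CC1=O | intermediate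
13 | (1R,3aR,8aR)-1,4,4,6-tetramethyl-1-(triethylsilyloxy)-2,3,3a,4,8,8a-hexahydroazulen-7(1H)-one | CC1=CC(C)(C)[C@@H]2CC[C@@](C)(O[Si](CC)(CC)CC)[C@@H]2CC1=O | intermediate
14 | (1R,3aR,7S,8aR)-1,4,4,6-tetramethyl-1-(triethylsilyloxy)-1,2,3,3a,4,7,8,8a-octahydroazulen-7-ol | CC1=CC(C)(C)[C@@H]2CC[C@@](C)(O[Si](CC)(CC)CC)[C@@H]2C[C@@H]1O | intermediate
15 | ethyl 2-[(1R,3aR,5S,8aR)-1,4,4,6-tetramethyl-1-(triethylsilyloxy)-1,2,3,3a,4,5,8,8a-octahydroazulen-5-yl]acetate | CCOC(=O)C[C@@H]1C(C)(C)[C@@H]2CC[C@@](C)(O[Si](CC)(CC)CC)[C@@H]2CC=C1C | intermediate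
16 | 2-[(1R,3aR,5S,8aR)-1,4,4,6-tetramethyl-1-(triethylsilyloxy)-1,2,3,3a,4,5,8,8a-octahydroazulen-5-yl]acetaldehyde | O=CC[C@@H]1C(C)(C)[C@@H]2CC[C@@](C)(O[Si](CC)(CC)CC)[C@@H]2CC=C1C | intermediate
17 | (E)-geranylacetone [(5E)-6,10-dimethylundeca-5,9-dien-2-one] | CC(=O)CC/C=C(\C)CCC=C(C)C | starting material
18 | 4-[(2R,3R)-3-{2-[(2R)-3,3-dimethyloxiran-2-yl]ethyl}-3-methyloxiran-2-yl]butan-2-one | CC(=O)CC[C@H]1O[C@]1(C)CC[C@H]1OC1(C)C | intermediate
19 | 6-[(2R,3R)-3-{2-[(2R)-3,3-dimethyloxiran-2-yl]ethyl}-3-methyloxiran-2-yl]-2-hydroxy-1-[(1R,3aR,5S,8aR)-1,4,4,6-tetramethyl-1-(triethylsilyloxy)-1,2,3,3a,4,5,8,8a-octahydroazulen-5-yl]hexan-4-one (both C2 epimers) | O=C(CC(O)C[C@@H]1C(C)(C)[C@@H]2CC[C@@](C)(O[Si](CC)(CC)CC)[C@@H]2CC=C1C)CC[C@H]1O[C@]1(C)CC[C@H]1OC1(C)C | intermediate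
20 | methanesulfonate of 19 (not isolated) | O=C(CC(OS(C)(=O)=O)C[C@@H]1C(C)(C)[C@@H]2CC[C@@](C)(O[Si](CC)(CC)CC)[C@@H]2CC=C1C)CC[C@H]1O[C@]1(C)CC[C@H]1OC1(C)C | intermediate
21 | (2E)-6-[(2R,3R)-3-{2-[(2R)-3,3-dimethyloxiran-2-yl]ethyl}-3-methyloxiran-2-yl]-1-[(1R,3aR,5S,8aR)-1,4,4,6-tetramethyl-1-(triethylsilyloxy)-1,2,3,3a,4,5,8,8a-octahydroazulen-5-yl]hex-2-en-4-one | O=C(/C=C/C[C@@H]1C(C)(C)[C@@H]2CC[C@@](C)(O[Si](CC)(CC)CC)[C@@H]2CC=C1C)CC[C@H]1O[C@]1(C)CC[C@H]1OC1(C)C | intermediate
22 | (3Z)-triethylsilyl enol ether of the 2,3-dihydro derivative of 21 (hex-3-en-4-yl silyl ether) | CC[Si](CC)(CC)O/C(CC[C@H]1O[C@]1(C)CC[C@H]1OC1(C)C)=C\CC[C@@H]1C(C)(C)[C@@H]2CC[C@@](C)(O[Si](CC)(CC)CC)[C@@H]2CC=C1C | intermediate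
23 | (2R,3R,4R)-3-{2-[(2R)-3,3-dimethyloxiran-2-yl]ethyl}-4-hydroxy-3-methyl-2-{2-[(1R,3aR,5S,8aR)-1,4,4,6-tetramethyl-1-(triethylsilyloxy)-1,2,3,3a,4,5,8,8a-octahydroazulen-5-yl]ethyl}cyclohexan-1-one (not isolated; in the flask as its C4 chloro(methyl)aluminium alkoxide) | O[C@@H]1CCC(=O)[C@H](CC[C@@H]2C(C)(C)[C@@H]3CC[C@@](C)(O[Si](CC)(CC)CC)[C@@H]3CC=C2C)[C@@]1(C)CC[C@H]1OC1(C)C | intermediate
24 | (3R,5aR,6R,9aR)-3-hydroxy-2,2,5a-trimethyl-6-{2-[(1R,3aR,5S,8aR)-1,4,4,6-tetramethyl-1-(triethylsilyloxy)-1,2,3,3a,4,5,8,8a-octahydroazulen-5-yl]ethyl}octahydro-1-benzoxepin-7(2H)-one (not isolated; in the flask as its C3 aluminium alkoxide) | CC1(C)O[C@@H]2CCC(=O)[C@H](CC[C@@H]3C(C)(C)[C@@H]4CC[C@@](C)(O[Si](CC)(CC)CC)[C@@H]4CC=C3C)[C@@]2(C)CC[C@H]1O | intermediate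
25 | (3R,5aR,6R,9aR)-3-hydroxy-6-{2-[(1R,3aR,5S,8aR)-1-hydroxy-1,4,4,6-tetramethyl-1,2,3,3a,4,5,8,8a-octahydroazulen-5-yl]ethyl}-2,2,5a-trimethyloctahydro-1-benzoxepin-7(2H)-one | CC1(C)O[C@@H]2CCC(=O)[C@H](CC[C@@H]3C(C)(C)[C@@H]4CC[C@@](C)(O)[C@@H]4CC=C3C)[C@@]2(C)CC[C@H]1O | intermediate
26 | sipholenol A: (3R,5aR,6R,7S,9aR)-6-{2-[(1R,3aR,5S,8aR)-1-hydroxy-1,4,4,6-tetramethyl-1,2,3,3a,4,5,8,8a-octahydroazulen-5-yl]ethyl}-2,2,5a,7-tetramethyldecahydro-1-benzoxepine-3,7-diol | CC1(C)O[C@@H]2CC[C@](C)(O)[C@H](CC[C@@H]3C(C)(C)[C@@H]4CC[C@@](C)(O)[C@@H]4CC=C3C)[C@@]2(C)CC[C@H]1O | intermediate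
27 | (5aR,6R,7S,9aR)-7-hydroxy-6-{2-[(1R,3aR,5S,8aR)-1-hydroxy-1,4,4,6-tetramethyl-1,2,3,3a,4,5,8,8a-octahydroazulen-5-yl]ethyl}-2,2,5a,7-tetramethyloctahydro-1-benzoxepin-3(2H)-one | CC1(C)O[C@@H]2CC[C@](C)(O)[C@H](CC[C@@H]3C(C)(C)[C@@H]4CC[C@@](C)(O)[C@@H]4CC=C3C)[C@@]2(C)CCC1=O | intermediate
28 | CNP0259752.1: 27 with the C9'=C10' alkene converted into the oxirane syn to the C11' side chain (C9' S; C10' R) | CC1(C)O[C@@H]2CC[C@](C)(O)[C@H](CC[C@@H]3C(C)(C)[C@@H]4CC[C@@](C)(O)[C@@H]4C[C@@H]4O[C@@]43C)[C@@]2(C)CCC1=O | target

**Step count and risks**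
Total step count: 19. Longest linear sequence: 18 steps (steps 1–11, then 13–19); step 12 is the one-step side branch.

Steps most likely to fail:

Step 16 (key cascade). Once the cyclohexanone has formed, the aluminium-bound C7 oxygen may open the terminal oxirane at the secondary C3 (6-exo, tetrahydropyran), or the activated oxirane may be captured by chloride before the seven-membered ring closes. The fallback sets out from 22 and closes the two rings in separate operations under different activation. The carbocyclisation is run alone (MeAlCl2, 1.1 equiv, CH2Cl2, −94 °C, quenched cold with Et3N/MeOH) and the hydroxy epoxy ketone 23 is isolated as the free alcohol. The oxepane is then closed with a silyl cation instead of an aluminium alkoxide (i-Pr3SiOTf, 2,6-lutidine, MeNO2, 0 °C), conditions under which a hydroxyl group opens a trisubstituted oxirane at the tertiary carbon and the counter-ion is non-nucleophilic, giving the 3-O-triisopropylsilyl oxepane F1. HF·pyridine in THF removes both silyl ethers and the route is rejoined at 25.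

Step 7 (SmI2 cyclisation). The dienone radical anion may be reduced further or couple intermolecularly, or the ring may close with the oxygen syn to C8' (wrong C6' epimer). The fallback sets out from 11 and makes the same C6'–C7' bond by palladium chemistry, setting the carbinol afterwards. The methyl ketone is converted through its kinetic potassium enolate (KN(SiMe3)2, PhNTf2, THF, −78 °C) into the but-1-en-2-yl triflate F2. A reductive Heck cyclisation with zerovalent palladium (Pd(OAc)2, PPh3, HCO2Na, DMF, 60 °C; 5-exo carbopalladation of the C7'=C8' enone arm, cis-fused for geometric reasons) gives the exocyclic methylene hydroazulenone F3. Mukaiyama hydration (Co(acac)2, PhSiH3, O2, i-PrOH) then generates the tertiary C6' radical, which should take up oxygen from the convex face, and the route is rejoined at 12.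

Step 19 (final epoxidation). The substrate's own facial bias (the allylic C11' side chain and the C6' hydroxyl) may override the catalyst and put the oxygen anti to the side chain. The fallback sets out from 27 and uses that bias instead of opposing it. NBS in THF/H2O at 0 °C should form the bromonium ion on the face anti to the side chain, and water opens it at the tertiary C10' from the side-chain face to give the bromohydrin F4. K2CO3 in MeOH then closes the oxirane with inversion at C9', which places the oxygen syn to the side chain and arrives at 28.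

Further compounds
F1 | step 16 | (3R,5aR,6R,9aR)-2,2,5a-trimethyl-6-{2-[(1R,3aR,5S,8aR)-1,4,4,6-tetramethyl-1-(triethylsilyloxy)-1,2,3,3a,4,5,8,8a-octahydroazulen-5-yl]ethyl}-3-[tri(propan-2-yl)silyloxy]octahydro-1-benzoxepin-7(2H)-one | CC1(C)O[C@@H]2CCC(=O)[C@H](CC[C@@H]3C(C)(C)[C@@H]4CC[C@@](C)(O[Si](CC)(CC)CC)[C@@H]4CC=C3C)[C@@]2(C)CC[C@H]1O[Si](C(C)C)(C(C)C)C(C)C
F2 | step 7 | 4-[(1R)-2,2,4-trimethyl-5-oxocyclohepta-3,6-dien-1-yl]but-1-en-2-yl trifluoromethanesulfonate | CC1=CC(C)(C)[C@H](CCC(=C)OS(=O)(=O)C(F)(F)F)C=CC1=O
F3 | step 7 | (3aR,8aR)-4,4,6-trimethyl-1-methylidene-2,3,3a,4,8,8a-hexahydroazulen-7(1H)-one | CC1=CC(C)(C)[C@@H]2CCC(=C)[C@@H]2CC1=O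
F4 | step 19 | bromohydrin of 27 (C9' bromide anti to the side chain; C10' hydroxyl syn to the side chain) | CC1(C)O[C@@H]2CC[C@](C)(O)[C@H](CC[C@@H]3C(C)(C)[C@@H]4CC[C@@](C)(O)[C@@H]4C[C@@H](Br)[C@]3(C)O)[C@@]2(C)CCC1=O
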